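**Assumptions.** The SMILES is read as (1R,6R,7S,8R,10S,4E)-6,8-diacetoxy-1,10-epoxygermacr-4-en-14-al, with C2 and C9 cis on the epoxide. The chiral base (step 5) is taken as whichever antipode delivers the drawn enantiomer. The sense of induction of the epoxidation catalyst (step 15) is assumed; the antipodal reagent is used if it proves opposite.

## Retrosynthetic overview

1. Target ⇐ cis-epoxidation of the ring-cis (1E) enal 18 ⇐ thermodynamic isomerisation of the ring-trans enal 17 ⇐ Pd/CO formylation of a C10 enol triflate (CO supplies C14).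
2. Ten-membered ring ⇐ anionic oxy-Cope ring expansion (6 → 10) of a 1-vinyl-2-isopropenylcyclohexan-1-olate, with the enolate trapped as the triflate.
3. That cyclohexanone (carrying the C6/C7/C8 triad) ⇐ enone 7 by α′-aldol with acetone and anti conjugate borylation.
4. Enone 7 ⇐ enantioselective desymmetrising β-elimination of the meso bis-silyloxy ketone 6 (key step).
5. Ketone 6 ⇐ all-cis hydrogenation of 2-isopropylphloroglucinol ⇐ phloroglucinol + 2-propanol. Ring order: six-membered ring (from the arene) → ten-membered ring → epoxide last.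

## Route

**Step 1**
Reactants: 1 phloroglucinol; 2 propan-2-ol
Product: 3, 2-isopropylbenzene-1,3,5-triol
Conditions: i-PrOH (1 equiv), phloroglucinol (4 equiv), MeSO3H, dioxane, 80 °C
Reagents that add atoms: none (2 is the alkylating reactant)
Why: Friedel–Crafts C-alkylation of a very electron-rich arene whose three CH positions are equivalent, so only one mono-isopropyl isomer can form and excess arene suppresses dialkylation.

**Step 2**
Reactants: 3
Product: 4, all-cis-2-isopropylcyclohexane-1,3,5-triol (meso; 1R,2s,3S,5r)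
Conditions: H2 (60 bar), 5% Rh/Al2O3, i-PrOH/H2O, cat. AcOH, 60 °C
Reagents that add atoms: none
Why: Heterogeneous arene hydrogenation (the dearomatisation) delivers all six hydrogens to one face, as in phloroglucinol → cis,cis-cyclohexane-1,3,5-triol, so both carbinols flanking the isopropyl carbon are cis to it.

**Step 3**
Reactants: 4
Product: 5, (3R,4s,5S)-3,5-dihydroxy-4-isopropylcyclohexan-1-one (meso)
Conditions: TEMPO (10 mol%), PhI(OAc)2 (1.05 equiv), MeCN/pH 7 buffer, 0 °C
Reagents that add atoms: none
Why: Oxoammonium (TEMPO) oxidation is strongly steric-sensitive, so the carbinol flanked by two CH2 groups is oxidised in preference to the two next to the isopropyl-bearing carbon; no stereocentre changes.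

**Step 4**
Reactants: 5
Product: 6, (3R,4s,5S)-3,5-bis(tert-butyldimethylsilyloxy)-4-isopropylcyclohexan-1-one (meso)
Conditions: TBSOTf (2.3 equiv), 2,6-lutidine, CH2Cl2, −78 °C
Reagents that add atoms: TBSOTf, CC(C)(C)[Si](C)(C)OS(=O)(=O)C(F)(F)F
Why: Standard silylation with the triflate at low temperature protects both hindered β-hydroxyls without β-elimination.

**Step 5 (key step)**
Reactants: 6
Product: 7, (4S,5R)-5-(tert-butyldimethylsilyloxy)-4-isopropylcyclohex-2-en-1-one
Conditions: C2-symmetric lithium bis(1-phenylethyl)amide (1.0 equiv; one antipode, chosen for the 4S,5R enone), LiCl, THF, −100 → −40 °C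
Reagents that add atoms: none
Why: Proposed new method: the C2-symmetric chiral lithium amide removes one of the two enantiotopic α-protons (Simpkins/Koga enantioselective deprotonation of meso cyclohexanones is the closest known reaction) and the resulting enolate expels the anti-periplanar axial β-silyloxy group (E1cB, as in 5-silyloxycyclohexenone chemistry), so the mirror symmetry is broken, the retained C5 silyl ether stays cis to the isopropyl group, and the enone blocks one α-position for later regiocontrol.

**Step 6**
Reactants: 7; 8 acetone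
Product: 9, (4S,5S,6S)-5-(tert-butyldimethylsilyloxy)-6-(2-hydroxypropan-2-yl)-4-isopropylcyclohex-2-en-1-one
Conditions: LDA, THF, −78 °C; acetone (excess); AcOH quench at −78 °C
Reagents that add atoms: none (8 is a reactant)
Why: Kinetic α′-deprotonation of the enone (the only enolisable site) and aldol addition anti to the pseudo-axial OTBS group; this new centre is destroyed in step 11, so its configuration is not critical.

**Step 7**
Reactants: 9
Product: 10, (2S,3S,4S,5R)-3-(tert-butyldimethylsilyloxy)-5-hydroxy-2-(2-hydroxypropan-2-yl)-4-isopropylcyclohexan-1-one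
Conditions: B2pin2, CuCl (5 mol%), DPEphos, NaOt-Bu (cat.), MeOH, THF, rt; then 30% H2O2, pH 7 buffer
Reagents that add atoms: hydrogen peroxide, OO (boron from B2pin2 is replaced by OH)
Why: Copper-catalysed conjugate borylation places boron on the enone β-carbon anti to the adjacent isopropyl group, and stereoretentive C–B oxidation gives the C5 alcohol trans to isopropyl (net inversion relative to the eliminated silyl ether).

**Step 8**
Reactants: 10
Product: 11, (2S,3S,4S,5R)-3,5-bis(tert-butyldimethylsilyloxy)-2-(2-hydroxypropan-2-yl)-4-isopropylcyclohexan-1-one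
Conditions: TBSOTf (1.1 equiv), 2,6-lutidine, CH2Cl2, −78 °C
Reagents that add atoms: TBSOTf, CC(C)(C)[Si](C)(C)OS(=O)(=O)C(F)(F)F
Why: The secondary alcohol is silylated much faster than the hindered tertiary one.

**Step 9**
Reactants: 11
Product: 12, (2R,3S,4S,5R)-3,5-bis(tert-butyldimethylsilyloxy)-4-isopropyl-2-(prop-1-en-2-yl)cyclohexan-1-one
Conditions: Burgess reagent, toluene, 50 °C
Reagents that add atoms: none
Why: Syn-elimination (Burgess dehydration) of the tertiary sulfamate takes one of six accessible methyl hydrogens in preference to the single hindered ring methine, giving the isopropenyl group under neutral conditions.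

**Step 10**
Reactants: 12; 13 vinylmagnesium bromide
Product: 14, (1R,2R,3S,4S,5R)-3,5-bis(tert-butyldimethylsilyloxy)-4-isopropyl-2-(prop-1-en-2-yl)-1-vinylcyclohexan-1-ol
Conditions: anhydrous CeCl3, vinylMgBr, THF, −78 °C
Reagents that add atoms: none (13 is a reactant)
Why: Organocerium 1,2-addition (no enolisation) occurs by equatorial attack anti to the α-isopropenyl group on the chair whose axial approach is blocked by an axial OTBS, giving the trans-divinyl carbinol; C1 and C2 are destroyed in step 11.

**Step 11**
Reactants: 14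
Product: 15, (1Z,5E,7R,8S,9R)-7,9-bis(tert-butyldimethylsilyloxy)-8-isopropyl-5-methylcyclodeca-1,5-dien-1-yl trifluoromethanesulfonate
Conditions: KHMDS (1.1 equiv), 18-crown-6, THF, 0 °C → rt; then PhNTf2, −78 → 0 °C
Reagents that add atoms: N-phenyl-bis(trifluoromethanesulfonimide), O=S(=O)(N(c1ccccc1)S(=O)(=O)C(F)(F)F)C(F)(F)F
Why: Anionic oxy-Cope rearrangement through the chair transition state with both alkenyl groups equatorial expands the ring to ten members, sets the E-trisubstituted C5=C6 alkene and gives a regio-defined enolate that is trapped on oxygen; the three carbinol/isopropyl centres are untouched.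

**Step 12**
Reactants: 15
Product: 16, (1Z,5E,7R,8S,9R)-7,9-diacetoxy-8-isopropyl-5-methylcyclodeca-1,5-dien-1-yl trifluoromethanesulfonate
Conditions: HF·pyridine, THF/pyridine, 0 °C → rt; then Ac2O, DMAP (one pot)
Reagents that add atoms: acetic anhydride, CC(=O)OC(C)=O
Why: Buffered fluoride desilylation followed by acylation with retention at both carbinols; it is done before the aldehyde exists so that the C9 alcohol cannot form a lactol with it.

**Step 13**
Reactants: 16
Product: 17, (1Z,5E,7R,8S,9R)-7,9-diacetoxy-8-isopropyl-5-methylcyclodeca-1,5-diene-1-carbaldehyde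
Conditions: Pd(PPh3)4 (5 mol%), CO (1 atm), Bu3SnH (1.1 equiv, slow addition), LiCl, THF, 50 °C
Reagents that add atoms: carbon monoxide, [C-]#[O+]
Why: Stille-type reductive carbonylation of the vinyl triflate installs the formyl carbon (C14) with retention of alkene geometry; the fast oxidative addition of the triflate outcompetes ionisation of the hindered allylic acetate.

**Step 14**
Reactants: 17
Product: 18, (1E,5E,7R,8S,9R)-7,9-diacetoxy-8-isopropyl-5-methylcyclodeca-1,5-diene-1-carbaldehyde (ring-cis enal)
Conditions: PhSH (10 mol%), Et3N (10 mol%), CH2Cl2, rt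
Reagents that add atoms: none
Why: Reversible thia-Michael addition/elimination equilibrates only the enal double bond to the more stable isomer, which has CHO trans to the β-carbon and a less strained cis,trans-cyclodecadiene.

**Step 15**
Reactants: 18
Product: 19, target
Conditions: 50% aq. H2O2 (1.5 equiv), 9-amino-9-deoxy-epi-quinidine (10 mol%), TFA (20 mol%), dioxane, 35 °C
Reagents that add atoms: hydrogen peroxide, OO
Why: Amine-catalysed (iminium) nucleophilic epoxidation of the α-branched enal leaves the acetates and the unactivated alkene intact; the catalyst selects the C1-Re/C10-Si face and ring closure gives the cis-epoxide (1R,10S).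

## Compound list

1 | phloroglucinol | Oc1cc(O)cc(O)c1 | starting material
2 | propan-2-ol | CC(C)O | starting material
3 | 2-isopropylbenzene-1,3,5-triol | CC(C)c1c(O)cc(O)cc1O | intermediate
4 | all-cis-2-isopropylcyclohexane-1,3,5-triol (meso) | O[C@H]1C[C@@H](O)[C@@H](C(C)C)[C@@H](O)C1 | intermediate
5 | (3R,4s,5S)-3,5-dihydroxy-4-isopropylcyclohexan-1-one | O=C1C[C@@H](O)[C@@H](C(C)C)[C@@H](O)C1 | intermediate
6 | (3R,4s,5S)-3,5-bis(TBSO)-4-isopropylcyclohexan-1-one | O=C1C[C@@H](O[Si](C)(C)C(C)(C)C)[C@@H](C(C)C)[C@@H](O[Si](C)(C)C(C)(C)C)C1 | intermediate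
7 | (4S,5R)-5-(TBSO)-4-isopropylcyclohex-2-en-1-one | O=C1C[C@@H](O[Si](C)(C)C(C)(C)C)[C@@H](C(C)C)C=C1 | intermediate
8 | acetone | CC(C)=O | starting material
9 | (4S,5S,6S)-5-(TBSO)-6-(2-hydroxypropan-2-yl)-4-isopropylcyclohex-2-en-1-one | O=C1[C@H](C(C)(C)O)[C@@H](O[Si](C)(C)C(C)(C)C)[C@@H](C(C)C)C=C1 | intermediate
10 | (2S,3S,4S,5R)-3-(TBSO)-5-hydroxy-2-(2-hydroxypropan-2-yl)-4-isopropylcyclohexan-1-one | O=C1[C@H](C(C)(C)O)[C@@H](O[Si](C)(C)C(C)(C)C)[C@@H](C(C)C)[C@H](O)C1 | intermediate
11 | (2S,3S,4S,5R)-3,5-bis(TBSO)-2-(2-hydroxypropan-2-yl)-4-isopropylcyclohexan-1-one | O=C1[C@H](C(C)(C)O)[C@@H](O[Si](C)(C)C(C)(C)C)[C@@H](C(C)C)[C@H](O[Si](C)(C)C(C)(C)C)C1 | intermediate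
12 | (2R,3S,4S,5R)-3,5-bis(TBSO)-4-isopropyl-2-(prop-1-en-2-yl)cyclohexan-1-one | O=C1[C@H](C(C)=C)[C@@H](O[Si](C)(C)C(C)(C)C)[C@@H](C(C)C)[C@H](O[Si](C)(C)C(C)(C)C)C1 | intermediate
13 | vinylmagnesium bromide | C=C[Mg]Br | starting material
14 | (1R,2R,3S,4S,5R)-3,5-bis(TBSO)-4-isopropyl-2-(prop-1-en-2-yl)-1-vinylcyclohexan-1-ol | O[C@]1(C=C)[C@H](C(C)=C)[C@@H](O[Si](C)(C)C(C)(C)C)[C@@H](C(C)C)[C@H](O[Si](C)(C)C(C)(C)C)C1 | intermediate
15 | (1Z,5E,7R,8S,9R)-7,9-bis(TBSO)-8-isopropyl-5-methylcyclodeca-1,5-dien-1-yl triflate | FC(F)(F)S(=O)(=O)O\C1=C/CC/C(C)=C/[C@@H](O[Si](C)(C)C(C)(C)C)[C@@H](C(C)C)[C@H](O[Si](C)(C)C(C)(C)C)C1 | intermediate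
16 | (1Z,5E,7R,8S,9R)-7,9-diacetoxy-8-isopropyl-5-methylcyclodeca-1,5-dien-1-yl triflate | FC(F)(F)S(=O)(=O)O\C1=C/CC/C(C)=C/[C@@H](OC(C)=O)[C@@H](C(C)C)[C@H](OC(C)=O)C1 | intermediate
17 | (1Z,5E,7R,8S,9R)-7,9-diacetoxy-8-isopropyl-5-methylcyclodeca-1,5-diene-1-carbaldehyde | O=C\C1=C/CC/C(C)=C/[C@@H](OC(C)=O)[C@@H](C(C)C)[C@H](OC(C)=O)C1 | intermediate
18 | (1E,5E,7R,8S,9R)-7,9-diacetoxy-8-isopropyl-5-methylcyclodeca-1,5-diene-1-carbaldehyde | O=C/C1=C/CC/C(C)=C/[C@@H](OC(C)=O)[C@@H](C(C)C)[C@H](OC(C)=O)C1 | intermediate
19 | (1R,6R,7S,8R,10S,4E)-6,8-diacetoxy-1,10-epoxygermacr-4-en-14-al | CC(=O)O[C@@H]1/C=C(\C)CC[C@H]2O[C@@]2(C=O)C[C@@H](OC(C)=O)[C@@H]1C(C)C | target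

## Totals and main risks

Total steps: 15. Longest linear sequence: 15 (fully linear from phloroglucinol).

Three steps most likely to fail, each with a fallback that changes the approach:

1. **Step 5 (desymmetrising elimination).** Enantioselectivity is unproven on this substrate, and a second elimination to 4-isopropylphenol is possible. Fallback: desymmetrise diol 5 with a lipase (enantioselective mono-acetylation), silylate the remaining hydroxyl, and eliminate the acetate with DBU to reach the same enone 7.
2. **Step 13 (reductive carbonylation).** Pd–H may reduce the allylic acetate. Fallback: couple the triflate with Bu3SnCH2OH (Stille hydroxymethylation, no hydride present) and oxidise the allylic alcohol with MnO2 to the enal.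
3. **Step 15 (epoxidation).** Facial selectivity on the flexible ten-membered ring may be poor or mismatched. Fallback: Luche-reduce 18 to the allylic alcohol, carry out a Sharpless asymmetric epoxidation (reagent-controlled and stereospecific), then oxidise with Dess–Martin periodinane to the epoxy aldehyde.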